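A one-step world has Q turning into X for as long as Q lasts, but the spring run still holds 63.4% of its charge at 6.3 h, and its last two readings differ by 2.05% of that charge.

| flask | Q | J | time |
|---|---|---|---|
| spring | 0.200 M | 0.00200 M |  |
| autumn | 0.120 M | 0.00200 M |  |
| noon | 0.200 M | 0.00100 M |  |
| dusk | 0.500 M | 0.00200 M | 6.3 h |

| run | time / h | [Q] / M |
|---|---|---|
| spring run | 0.36 | 0.1911 |
| spring run | 1.1 | 0.1738 |
| spring run | 2.1 | 0.1549 |
| spring run | 3.3 | 0.1417 |
| spring run | 4.7 | 0.1309 |
| spring run | 6.3 | 0.1268 |
| autumn run | 0.36 | 0.1078 |
| autumn run | 1.1 | 0.0919 |
| autumn run | 2.1 | 0.0758 |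
| autumn run | 3.3 | 0.0669 |
| autumn run | 4.7 | 0.0572 |
| autumn run | 6.3 | 0.0601 |
| noon run | 0.36 | 0.1987 |
| noon run | 1.1 | 0.1909 |
| noon run | 2.1 | 0.1870 |
| noon run | 3.3 | 0.1851 |
| noon run | 4.7 | 0.1802 |
| noon run | 6.3 | 0.1839 |

(standard deviation of a reading: 0.002 M)

- the exponent of [Q] in the starting rate at the charge of the spring run (at the point where two percent of the Q have become X) (one fixed amount of X, the same in the runs compared)
- the exponent of [J] in the starting rate at the charge of the spring run (at the point where two percent of the Q have become X)
- Q in the dusk run at 6.3 h, as a share of the Q charged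
- which of these the readings show (the catalyst dies by itself / nothing beyond the main steps / the product ties up the catalyst / the catalyst wakes slowly)

- Overall: Q -> X, with J as catalyst.
- Constant volume, constant temperature.
- What is held in complexes is read along with the free species.
- An order is taken over about fifteen percent of the charge, up and down.

Through its second reading, the spring run turns 0.119 h⁻¹ of its charge, its early pace, and it ends at 36.6% turned. The quantity to carry is the run-out time, 3.07 h: the final share turned divided by the early pace. It marks the crossing from pace to stall, a lifetime of the rate. The autumn run, with pace 0.213 h⁻¹ and 49.9% turned, gives a shorter 2.34 h.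

For the dusk run, the spring J is the one that counts, so the noon run, at half that J, does not enter this reckoning. One reading's scatter is 7.63% of the spring loss behind the pace, but that pace enters the dusk reckoning twice, once as the early pace and once inside the run-out time, and the two entries pull in opposite directions. A spring pace higher by that part gives a dusk run-out time of 4.77 h and 17.9% turned at 6.3 h; one lower by that part gives 7.01 h and 18.3% turned. The gap between the run-out times, stretched to the dusk charge, has its error multiplied by 3.75.

The reckoning here takes the run-out time as straight in the charge, keeps the early amount per hour of the spring run, and lets the pace die exponentially: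

run-out time, dusk: 5.80 h

early pace, dusk: 0.0476 h⁻¹

share turned by 6.3 h: 18.3%

share left: 81.7%

The forecast reads the stall by the clock as well “stopping follows time, not product”, and gives 82% left, exponents 0.3 in Q and 1.6 in J, and the catalyst dies by itself.

    J + Q ⇌ JQ, settled at all times (10.80 M⁻¹)
    JQ + J → X + 2 J (34310 M⁻¹ h⁻¹)
    J → Zu (0.5328 h⁻¹)

The dusk run holds 85.4% of its charge at 6.3 h, the answer is the catalyst dies by itself, and the exponents are −0.35 in Q and 2.1 in J. That negative exponent goes with a dusk pace below the one carried: at 5.80 h, the 14.6% turned asks for 0.0379 h⁻¹, less than 0.0476 h⁻¹. In the noon run, the rate 0.0061 M h⁻¹ is 0.0306 h⁻¹ of its charge; over 3.07 h that makes 9.39%, and the last noon reading shows 8.05% turned.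

The data were computed with made-up constants; scatter was added.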